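**Assumptions:** The SMILES has a linear C20 (n‑icosyl) chain on the quinone, i.e. 2‑hydroxy‑3‑icosyl‑5‑methoxy‑1,4‑benzoquinone (C27H46O4). The molecule is achiral with no stereocentres, so no stereocontrol is required. Icosanal is made fresh from icosan‑1‑ol because long‑chain aldehydes store poorly.

## Retrosynthetic overview

1. Target ⇒ regioselective mono‑O‑methylation (C5–OH) of 2,5‑dihydroxy‑3‑icosyl‑1,4‑benzoquinone.
2. C3–C1′ bond ⇒ 2,5‑dihydroxy‑1,4‑benzoquinone + icosanal by organocatalytic reductive alkylation (Knoevenagel, then Hantzsch ester hydride transfer).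
3. Icosanal ⇐ icosan‑1‑ol by oxidation.
4. No ring is formed; the quinone ring is purchased intact.

## Route

**Step 1**
Reactants: 1, icosan‑1‑ol
Product: 2, icosanal
Conditions: TEMPO (10 mol %), PhI(OAc)2 (1.1 equiv), CH2Cl2, rt, 3–4 h; use crude or after a short silica plug, immediately
Reagents that add atoms: none
Why: TEMPO/oxoammonium oxidation of a primary alcohol in anhydrous CH2Cl2 stops cleanly at the aldehyde, and runs at rt where the waxy alcohol is soluble.

**Step 2**
Reactants: 2, icosanal (1.0 equiv, added slowly); 3, 2,5‑dihydroxy‑1,4‑benzoquinone (1.5–2 equiv)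
Product: 4, 2,5‑dihydroxy‑3‑icosyl‑1,4‑benzoquinone
Conditions: Hantzsch ester (diethyl 2,6‑dimethyl‑1,4‑dihydropyridine‑3,5‑dicarboxylate, 1.1 equiv), L‑proline (20 mol %), CH2Cl2/EtOH, rt→40 °C, 12–24 h; air‑exposed work‑up, wash out excess 3, recrystallise
Reagents that add atoms: none beyond reactants 2 and 3 (the Hantzsch ester delivers only hydrogen)
Why: Three‑component reductive alkylation: proline‑catalysed Knoevenagel condensation at the nucleophilic C3–H of the vinylogous acid gives an alkylidene (quinone methide) that is reduced in situ by the Hantzsch ester. Fast reduction prevents bis‑adducts, and excess 3 suppresses 3,6‑dialkylation.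

**Step 3**
Reactants: 4, 2,5‑dihydroxy‑3‑icosyl‑1,4‑benzoquinone; 5, methanol
Product: 6, irisoquin D (2‑hydroxy‑3‑icosyl‑5‑methoxy‑1,4‑benzoquinone)
Conditions: MeOH/CHCl3 (cosolvent for solubility), cat. conc. H2SO4, reflux, 2–6 h (TLC control); cool and crystallise
Reagents that add atoms: methanol, CO
Why: Acid‑catalysed vinylogous Fischer esterification (addition–elimination of MeOH). Only the C5–OH next to the ring C–H reacts, because the C2–OH flanked by the icosyl chain is sterically shielded, as with 3‑alkyl‑2‑hydroxynaphthoquinones, which resist MeOH/H+.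

## Compound list

1 | icosan‑1‑ol | CCCCCCCCCCCCCCCCCCCCO | starting material
2 | icosanal | CCCCCCCCCCCCCCCCCCCC=O | intermediate
3 | 2,5‑dihydroxy‑1,4‑benzoquinone | O=C1C=C(O)C(=O)C=C1O | starting material
4 | 2,5‑dihydroxy‑3‑icosyl‑1,4‑benzoquinone | CCCCCCCCCCCCCCCCCCCCC1=C(O)C(=O)C=C(O)C1=O | intermediate
5 | methanol | CO | starting material (reagent/solvent)
6 | irisoquin D, 2‑hydroxy‑3‑icosyl‑5‑methoxy‑1,4‑benzoquinone (achiral) | CCCCCCCCCCCCCCCCCCCCC1=C(O)C(=O)C=C(OC)C1=O | target

## Summary

Total steps: 3. Longest linear sequence: 3 (2 if icosanal is bought).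

Steps most likely to fail, with fallbacks that change the approach:

1. **Step 3 (regioselectivity, over‑methylation to the 2,5‑dimethoxyquinone).** Fallback: reverse the order. Mono‑saponify 2,5‑dimethoxy‑1,4‑benzoquinone to 2‑hydroxy‑5‑methoxy‑1,4‑benzoquinone, then run the reductive alkylation with 2 on that compound. Only C3, next to the free OH, is nucleophilic, so the regiochemistry is fixed by construction.
2. **Step 2 (dialkylation, bis‑quinonylmethane adducts, quinone reduction, poor solubility).** Fallback: aromatic route. Lithiate 1,2,4,5‑tetramethoxybenzene (n‑BuLi/TMEDA) and alkylate with 1‑bromoicosane, oxidise with CAN to 2,5‑dimethoxy‑3‑icosyl‑1,4‑benzoquinone, then selectively hydrolyse the hindered C2–OMe with HClO4.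
3. **Step 1 (aldehyde over‑oxidation or oligomerisation before use).** Fallback: avoid the aldehyde. Alkylate 3 by decarboxylative radical alkylation with henicosanoic acid (AgNO3/(NH4)2S2O8, or the derived diacyl peroxide under Fieser conditions) to give 4 directly.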